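the same everywhere: G 1.4 M; L 1.26 M
- ash: Q 0.65 M; run made earlier
- autumn: Q 1.10 M; time 2.0 min
- dawn: Q 1.70 M; time 2.0 min
ash run (percent of the G charged)

| time / s | G / % | X / % |
|---|---|---|
| 10.0 | 81.0 | 18.4 |
| 12.0 | 78.9 | 19.2 |
| 25.0 | 73.2 | 21.8 |
| 60.0 | 68.4 | 20.3 |

(readings scatter by 0.5 percentage points)
- no earlier run changes the charge of Q; that part of a forecast is a guess
1. part of the G that has reacted at the end, autumn
2. part of the G that has reacted at the end, dawn
3. what raising the concentration of Q from its lowest to its highest value here does to the part of the G that has reacted (changes below 5 percentage points count as none) (it falls / it rises / no change)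

**The balance.** In a closed flask of constant volume, G that goes must stand somewhere. So for ash I wrote M, the missing part: what the G charged holds neither as G nor as X. Late in ash, the readings of X fell while M grew, so I read M as what X became. I took a one-way first-order step with rate constant k, the leak constant: the gain of M over the time integral of X.

**What mattered.** Between the last two ash readings M gained 6.3 percentage points. Four readings enter that gain, each scattering by 0.5 points, so it was uncertain by 1 point, or 15.9% of itself. The mean X, 21.1%, carried 1.68% of itself, a smaller error. So the gain of M was the number to watch. No earlier run changes Q, so I assumed the same k for autumn and dawn.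

**The number.** That gave k = 0.00855 /s. Integrating dX/dt = -kX, with all X born at the start, leaves at time t a share f = exp(-kt) of the reacted G as X. At 2.0 min that was f = 35.8%, between 30.5% and 42.2%. But G still fell 4.8 points between those ash readings, so some X is younger, and I expected a share at f or above. This splits the reacted G; its total stayed a guess.

**The forecast.** It gave 53% (41% to 66%) for autumn and 74% (55% to 90%) for dawn, and on the trend said "it rises", reasoning that “Q therefore looks limiting”.

**The outcome.** Autumn reached 46.4% and dawn 60.6%. On the trend the answer is "it rises", by 14 points.

    G + D ⇌ Z + X (K = 3.40, k = 0.686 /M/s)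
    D + Z ⇌ L, settled at all times (K = 76.7 /M)
    Z + Q ⇌ E (K = 150 /M, k = 0.161 /M/s)
    X ⇌ J (K = 4.50, k = 0.0109 /s)

**The split.** In autumn free Q ended at 3.30% of its charge, less than the 54% of G still free. X held 19.3% of the G charged, a share of 41.6% of the reacted G, against f = 35.8%. In dawn X held 26.0%, a share of 42.9%. In a flask like autumn but with 0.56 M of G, at the same time, 86.3% of the G charged had reacted and X held 37.4% of that charge, a share of 43.3%.

The numbers in the tables are calculated with made-up constants; scatter was added.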